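Ring D is opened between its oxygen and C16: the γ-lactone, and through it the dihydrofuran, goes back to a spiro-cyclobutanone. The step exploits that C13, the atom shared by rings C and D, bears the methylene groups C14 and C16, both bonded to carbonyl C15, so that C13 is not yet stereogenic. One catalyst-controlled Baeyer–Villiger oxidation inserts oxygen into C15–C16, enlarges the four-membered ring to ring D and fixes C13 as R. The precursor, 9α,13-epoxy-15,16-cyclolabd-8(17)-en-15-one, is reached from (+)-manool via a C9 spirolactone, double methylenation and a dichloroketene cycloaddition; its C8 methylene is later turned into the 7-oxo-8-acetoxy unit.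

Key step: step 8

Remark: labdane numbering is used, α/β denote the faces of the decalin (C10 methyl β), and (+)-manool is taken as the commercial chiral-pool source of C1–C13, the C8 methylene and the ring A/B stereocentres.
Remark: centres that form as mixtures and do not survive to the target (C15 of the lactol and acetals, C8 of the ozonides, C15 of the perhydrate) are left open in the SMILES; the dichloro ketone is drawn as one C13 epimer.

Step 1
Reactants: 1 (+)-manool
Product: 2 14,15-dinorlabd-8(17)-en-13-one
Conditions: KMnO4, acetone/H2O, 0 °C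
Reagents that add atoms: none
Why: Permanganate degradation of a tertiary vinyl carbinol (dihydroxylation, glycol cleavage and loss of the resulting one-carbon acid) should remove C14 and C15 and leave the C13 methyl ketone, the unhindered vinyl group reacting faster than the C8 methylene that is shielded by C9 and the C10 methyl, with no ring stereocentre touched.

Step 2
Reactants: 2 14,15-dinorlabd-8(17)-en-13-one
Product: 3 14,15,16-trinorlabd-8(17)-en-13-oic acid
Conditions: Br2, NaOH, H2O/1,4-dioxane, 0 °C; then HCl
Reagents that add atoms: sodium hydroxide [Na+].[OH-]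
Why: Haloform reaction, in which exhaustive base-mediated bromination of the methyl group and acyl substitution by hydroxide expel bromoform and leave C13 as the carboxylate, while cold alkaline hypobromite should not add to the hindered alkene.

Step 3
Reactants: 3 14,15,16-trinorlabd-8(17)-en-13-oic acid
Product: 5 8-oxo-14,15,16,17-tetranorlabdan-13-oic acid, via ozonide 4 (not isolated)
Conditions: O3, CH2Cl2, −78 °C; then Me2S, −78 °C → rt
Reagents that add atoms: ozone [O-][O+]=O
Why: Ozonolysis (dipolar cycloaddition, cycloreversion, recombination to the ozonide and reductive cleavage) removes C17 as formaldehyde and gives the C8 ketone, whose 9α-H epimer with the equatorial side chain is the stable one and whose C9 is made planar in the next step anyway.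

Step 4
Reactants: 5 8-oxo-14,15,16,17-tetranorlabdan-13-oic acid
Product: 6 14,15,16,17-tetranorlabd-8-en-13,8-olide
Conditions: Ac2O, NaOAc, 140 °C
Reagents that add atoms: none
Why: Enol lactonisation of a 5-oxo acid through the mixed anhydride, which under these equilibrating conditions should give the ring-fused tetrasubstituted C8=C9 enol lactone and thereby ties the coming oxygenation to C9 instead of C7.

Step 5
Reactants: 6 14,15,16,17-tetranorlabd-8-en-13,8-olide
Product: 8 8-oxo-14,15,16,17-tetranorlabdan-13,9α-olide, via epoxy lactone 7 (not isolated)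
Conditions: dimethyldioxirane, acetone/CH2Cl2, 0 °C; evaporate; then NaOMe (10 mol %), THF, 0 °C → rt
Reagents that add atoms: dimethyldioxirane CC1(C)OO1
Why: Epoxidation of the enol ester on the α face, opposite the axial C10 methyl, followed by methoxide-initiated acyl transfer (acyloxy epoxide to α-acyloxy ketone rearrangement, a Rubottom-type oxygenation) in which the opened lactone releases the C8 ketone and the 9α-alkoxide that recloses on C13 as the spiro γ-lactone, so the C9–O bond made on the α face is never broken and fixes C9.

Step 6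
Reactants: 8 8-oxo-14,15,16,17-tetranorlabdan-13,9α-olide
Product: 9 9α,13-epoxy-14,15-dinorlabda-8(17),13(16)-diene
Conditions: (C5H5)2Ti(CH3)2 (5 equiv), toluene/THF, 65 °C, dark; filtration through basic Al2O3
Reagents that add atoms: dimethyltitanocene C[Ti](C)(C1C=CC=C1)C1C=CC=C1
Why: Petasis methylenation, in which the titanocene methylidene formed on heating converts both the hindered C8 ketone and the lactone carbonyl into C=CH2 through oxatitanacyclobutanes under neutral conditions, which keeps the exocyclic enol ether from isomerising and stays below the temperature at which the allyl vinyl ether unit of 9 could undergo Claisen ring expansion.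

Step 7
Reactants: 9 9α,13-epoxy-14,15-dinorlabda-8(17),13(16)-diene; 10 trichloroacetyl chloride
Product: 12 9α,13-epoxy-15,16-cyclolabd-8(17)-en-15-one, via dichlorocyclobutanone 11 (not isolated)
Conditions: 10 (1.5 equiv), Zn(Cu), Et2O/DME, 0 °C → rt; filter; then Zn, NH4Cl, MeOH, rt
Reagents that add atoms: trichloroacetyl chloride ClC(=O)C(Cl)(Cl)Cl
Why: Ketene–enol ether [2+2] cycloaddition followed by reductive dechlorination, in which dichloroketene bonds through its carbonyl carbon to the nucleophilic CH2 terminus and through CCl2 to C13 far faster than it reacts with the hindered unactivated C8 methylene, and zinc then removes both chlorines so that the two arms on C13 become identical and the face of the cycloaddition is of no consequence.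

Step 8
Reactants: 12 9α,13-epoxy-15,16-cyclolabd-8(17)-en-15-one
Product: 14 (13R)-9α,13-epoxylabd-8(17)-en-15,16-olide, via Criegee adduct 13 (not isolated)
Conditions: 30% aq. H2O2 (1.5 equiv), (R)-3,3'-bis(2,4,6-triisopropylphenyl)-1,1'-binaphthyl-2,2'-diyl hydrogen phosphate (10 mol %), CHCl3, −40 °C
Reagents that add atoms: hydrogen peroxide OO
Why: The phosphoric acid activates the strained C15 carbonyl and H2O2 together, so the perhydrate 13 forms inside the chiral pocket, where the peroxide is held so that only one of the two diastereotopic C–C bonds lies antiperiplanar to O–O, and that methylene (C16, on the face of ring C that carries C8) shifts from C15 to oxygen with loss of water. The closest known reaction type is the chiral Brønsted acid/H2O2 Baeyer–Villiger desymmetrisation of prochiral 3-substituted cyclobutanones. Ring D is not closed by a cyclisation but arises by ring expansion, a 1,2-shift of carbon to oxygen that turns the four-membered carbocycle into the five-membered lactone. C13 becomes a stereocentre without any bond to it being made or broken, and its R configuration is decided only by which arm migrates, that is by the (R)-catalyst acting on a substrate whose centres at C9 and C10 make the two arms diastereotopic. The step needs group selectivity between C16 and C14 and chemoselectivity for the ketone: ring strain makes the cyclobutanone the only group that H2O2 attacks under weak acid, the C8=C17 alkene does not react with H2O2 in the absence of a peracid or metal, the ring C oxygen on C13 offers the catalyst a hydrogen-bond contact next to the reacting centre, and −40 °C with a mild acid should keep the 3-alkoxycyclobutanone from opening.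

Step 9
Reactants: 14 (13R)-9α,13-epoxylabd-8(17)-en-15,16-olide
Product: 15 (13R)-9α,13:15,16-diepoxylabd-8(17)-en-15-ol
Conditions: iBu2AlH (1.1 equiv), CH2Cl2, −78 °C; aq. KNaC4H4O6
Reagents that add atoms: none
Why: Partial reduction of a γ-lactone, in which the tetrahedral aluminium hemiacetal is stable at −78 °C and gives the lactol on hydrolysis while the alkene and the ring C ether are inert to the hydride, C15 forming as both anomers, which is immaterial because it ends as an sp2 carbon.

Step 10
Reactants: 15 (13R)-9α,13:15,16-diepoxylabd-8(17)-en-15-ol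
Product: 16 (13R)-15-methoxy-9α,13:15,16-diepoxylabd-8(17)-ene
Conditions: MeOH, PPTS (cat.), rt
Reagents that add atoms: methanol CO
Why: Acid-catalysed acetalisation through the cyclic oxocarbenium ion (Fischer-type glycosidation) stores ring D as a methyl acetal that tolerates ozone, enolate and Grignard chemistry, and the weak pyridinium acid should not ionise the tertiary allylic C9–O bond.

Step 11
Reactants: 16 (13R)-15-methoxy-9α,13:15,16-diepoxylabd-8(17)-ene
Product: 18 (13R)-15-methoxy-9α,13:15,16-diepoxy-17-norlabdan-8-one, via ozonide 17 (not isolated)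
Conditions: O3, CH2Cl2, −78 °C, Sudan Red 7B end point; then Me2S, −78 °C → rt
Reagents that add atoms: ozone [O-][O+]=O
Why: Ozonolysis of the exocyclic alkene releases the C8 ketone that the methylene has masked since step 6, and stopping at the indicator end point prevents the slower ozone insertion into the acetal C–H bond.

Step 12
Reactants: 18 (13R)-15-methoxy-9α,13:15,16-diepoxy-17-norlabdan-8-one
Product: 20 (13R)-7α-hydroxy-15-methoxy-9α,13:15,16-diepoxy-17-norlabdan-8-one, via potassium enolate 19 (not isolated)
Conditions: KN(SiMe3)2, THF, −78 °C; then 2-(phenylsulfonyl)-3-phenyloxaziridine, −78 °C; aq. NH4Cl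
Reagents that add atoms: 2-(phenylsulfonyl)-3-phenyloxaziridine O=S(=O)(c1ccccc1)N1OC1c1ccccc1
Why: Davis oxidation, for which the ketone can enolise only towards C7 because C9 is quaternary, and in which oxygen transfer to the enolate should occur axially on the α face through a chair-like transition state (β attack would pass through a boat with a flagpole clash with the C10 methyl), giving the 7α-alcohol as a temporary centre that is oxidised away in step 15.

Step 13
Reactants: 20 (13R)-7α-hydroxy-15-methoxy-9α,13:15,16-diepoxy-17-norlabdan-8-one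
Product: 21 (13R)-15-methoxy-9α,13:15,16-diepoxylabdane-7α,8β-diol
Conditions: MeMgBr (4 equiv), THF, −78 → 0 °C; aq. NH4Cl
Reagents that add atoms: methylmagnesium bromide C[Mg]Br
Why: Grignard addition to an α-hydroxy ketone, in which, after deprotonation of O7–H, methyl should enter along the equatorial trajectory on the α face because the axial β approach is blocked by the syn-axial C10 methyl and the magnesium alkoxide bridged to the axial ring C oxygen holds the reagent under the ring, which sets C8 with the methyl α and the hydroxyl β.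

Step 14
Reactants: 21 (13R)-15-methoxy-9α,13:15,16-diepoxylabdane-7α,8β-diol
Product: 23 (13R)-9α,13:15,16-diepoxylabd-14-ene-7α,8β-diol, via bis-silyl ether 22 (not isolated)
Conditions: TMSOTf (4 equiv), iPr2NEt (6 equiv), CH2Cl2, −78 → 0 °C; aq. NaHCO3; then K2CO3, MeOH, 0 °C
Reagents that add atoms: none
Why: Silyl triflate/amine-mediated conversion of an acetal into an enol ether, in which both hydroxyls are silylated, ionisation of the C15 methoxy group gives the ring D oxocarbenium ion that can lose a proton only from C14, so the C14=C15 enol ether forms in an amine-buffered medium, and basic methanolysis then frees the two hydroxyls without exposing the acid-labile spiro dihydrofuran to acid.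

Step 15
Reactants: 23 (13R)-9α,13:15,16-diepoxylabd-14-ene-7α,8β-diol
Product: 24 (13R)-8β-hydroxy-9α,13:15,16-diepoxylabd-14-en-7-one
Conditions: SO3·pyridine, DMSO, iPr2NEt, CH2Cl2, 0 °C; aq. NaHCO3
Reagents that add atoms: none
Why: Parikh–Doering oxidation turns the secondary C7 alcohol into the ketone in a basic medium that should leave the tertiary C8 alcohol, the diol C–C bond and the enol ether untouched, and it removes the temporary C7 stereocentre.

Step 16
Reactants: 24 (13R)-8β-hydroxy-9α,13:15,16-diepoxylabd-14-en-7-one
Product: 25 (13R)-8β-acetoxy-9α,13:15,16-diepoxylabd-14-en-7-one (target)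
Conditions: Ac2O, DMAP, Et3N, CH2Cl2, 40 °C
Reagents that add atoms: acetic anhydride CC(=O)OC(C)=O
Why: DMAP-catalysed acylation through the N-acetylpyridinium ion should esterify the hindered axial tertiary α-ketol while the basic medium protects the acid-sensitive rings C and D, and no stereocentre changes.

Compound list
1 | (+)-manool, (13R)-labda-8(17),14-dien-13-ol | C=C1CC[C@H]2C(C)(C)CCC[C@]2(C)[C@H]1CC[C@@](C)(O)C=C | starting material
2 | 14,15-dinorlabd-8(17)-en-13-one (methyl ketone on the 9β side chain) | C=C1CC[C@H]2C(C)(C)CCC[C@]2(C)[C@H]1CCC(C)=O | intermediate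
3 | 14,15,16-trinorlabd-8(17)-en-13-oic acid | C=C1CC[C@H]2C(C)(C)CCC[C@]2(C)[C@H]1CCC(=O)O | intermediate
4 | ozonide of 3 (spiro-1,2,4-trioxolane at C8, C8 open) | C12(OCOO1)CC[C@H]3C(C)(C)CCC[C@]3(C)[C@H]2CCC(=O)O | intermediate
5 | 8-oxo-14,15,16,17-tetranorlabdan-13-oic acid (9α-H) | O=C1CC[C@H]2C(C)(C)CCC[C@]2(C)[C@H]1CCC(=O)O | intermediate
6 | 14,15,16,17-tetranorlabd-8-en-13,8-olide (enol δ-lactone, C8=C9) | O=C1CCC2=C(CC[C@H]3C(C)(C)CCC[C@]23C)O1 | intermediate
7 | 8α,9α-epoxy-14,15,16,17-tetranorlabdan-13,8-olide | O=C1CC[C@@]23O[C@]2(O1)CC[C@H]4C(C)(C)CCC[C@]34C | intermediate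
8 | 8-oxo-14,15,16,17-tetranorlabdan-13,9α-olide (spiro γ-lactone, oxygen on the α face of C9) | O=C1CC[C@H]2C(C)(C)CCC[C@]2(C)[C@@]12CCC(=O)O2 | intermediate
9 | 9α,13-epoxy-14,15-dinorlabda-8(17),13(16)-diene | C=C1CC[C@H]2C(C)(C)CCC[C@]2(C)[C@@]12CCC(=C)O2 | intermediate
10 | trichloroacetyl chloride | ClC(=O)C(Cl)(Cl)Cl | starting material
11 | 16,16-dichloro-9α,13-epoxy-15,16-cyclolabd-8(17)-en-15-one (CCl2 on C13, drawn syn to C8; either C13 epimer serves) | C=C1CC[C@H]2C(C)(C)CCC[C@]2(C)[C@@]12CC[C@]1(CC(=O)C1(Cl)Cl)O2 | intermediate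
12 | 9α,13-epoxy-15,16-cyclolabd-8(17)-en-15-one | C=C1CC[C@H]2C(C)(C)CCC[C@]2(C)[C@@]12CCC1(CC(=O)C1)O2 | intermediate
13 | 15-hydroperoxy-9α,13-epoxy-15,16-cyclolabd-8(17)-en-15-ol (Criegee adduct, C15 open) | C=C1CC[C@H]2C(C)(C)CCC[C@]2(C)[C@@]12CCC1(CC(O)(OO)C1)O2 | intermediate
14 | (13R)-9α,13-epoxylabd-8(17)-en-15,16-olide | C=C1CC[C@H]2C(C)(C)CCC[C@]2(C)[C@@]12CC[C@]1(CC(=O)OC1)O2 | intermediate
15 | (13R)-9α,13:15,16-diepoxylabd-8(17)-en-15-ol (lactol, C15 anomers) | C=C1CC[C@H]2C(C)(C)CCC[C@]2(C)[C@@]12CC[C@]1(CC(O)OC1)O2 | intermediate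
16 | (13R)-15-methoxy-9α,13:15,16-diepoxylabd-8(17)-ene (C15 anomers) | C=C1CC[C@H]2C(C)(C)CCC[C@]2(C)[C@@]12CC[C@]1(CC(OC)OC1)O2 | intermediate
17 | ozonide of 16 (spiro-1,2,4-trioxolane at C8, C8 open) | C12(OCOO1)CC[C@H]3C(C)(C)CCC[C@]3(C)[C@@]24CC[C@]5(CC(OC)OC5)O4 | intermediate
18 | (13R)-15-methoxy-9α,13:15,16-diepoxy-17-norlabdan-8-one | O=C1CC[C@H]2C(C)(C)CCC[C@]2(C)[C@@]12CC[C@]1(CC(OC)OC1)O2 | intermediate
19 | potassium 7-en-8-olate of 18 | [K+].[O-]C1=CC[C@H]2C(C)(C)CCC[C@]2(C)[C@@]12CC[C@]1(CC(OC)OC1)O2 | intermediate
20 | (13R)-7α-hydroxy-15-methoxy-9α,13:15,16-diepoxy-17-norlabdan-8-one | O=C1[C@H](O)C[C@H]2C(C)(C)CCC[C@]2(C)[C@@]12CC[C@]1(CC(OC)OC1)O2 | intermediate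
21 | (13R)-15-methoxy-9α,13:15,16-diepoxylabdane-7α,8β-diol (C17 methyl α) | C[C@]1(O)[C@H](O)C[C@H]2C(C)(C)CCC[C@]2(C)[C@@]12CC[C@]1(CC(OC)OC1)O2 | intermediate
22 | (13R)-7α,8β-bis(trimethylsilyloxy)-9α,13:15,16-diepoxylabd-14-ene | C[C@]1(O[Si](C)(C)C)[C@H](O[Si](C)(C)C)C[C@H]2C(C)(C)CCC[C@]2(C)[C@@]12CC[C@]1(C=COC1)O2 | intermediate
23 | (13R)-9α,13:15,16-diepoxylabd-14-ene-7α,8β-diol | C[C@]1(O)[C@H](O)C[C@H]2C(C)(C)CCC[C@]2(C)[C@@]12CC[C@]1(C=COC1)O2 | intermediate
24 | (13R)-8β-hydroxy-9α,13:15,16-diepoxylabd-14-en-7-one | C[C@]1(O)C(=O)C[C@H]2C(C)(C)CCC[C@]2(C)[C@@]12CC[C@]1(C=COC1)O2 | intermediate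
25 | (13R)-8β-acetoxy-9α,13:15,16-diepoxylabd-14-en-7-one (CNP0165143.1) | CC(=O)O[C@@]1(C)C(=O)C[C@H]2C(C)(C)CCC[C@]2(C)[C@@]12CC[C@]1(C=COC1)O2 | target

Total step count: 16. Longest linear sequence: 16 steps (1 to 25); 10 enters at step 7.

Steps most likely to fail

Step 8. The process at risk is weak or reversed discrimination between the two methylene groups by the catalyst, since the resident stereocentres lie three bonds from C15, together with acid-induced opening of the donor–acceptor cyclobutanone. The fallback sets out from 12 and gives up catalyst control: uncatalysed Baeyer–Villiger oxidation with 30% H2O2 in 2,2,2-trifluoroethanol at rt needs no acid and should give 14 together with its C13 epimer, (13S)-9α,13-epoxylabd-8(17)-en-15,16-olide F1. The two are diastereomers and are separated by chromatography; the route resumes at 14.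

Step 13. The process at risk is loss of facial control in the Grignard addition (competing β attack, or base-induced isomerisation of the α-ketol), caused by the axial C7 oxygen that flanks the α face. The fallback sets out from 18 and replaces steps 12 to 15.
- Claisen–Schmidt condensation with PhCHO (KOH, EtOH, rt) should give the (E)-7-benzylidene ketone F2, in which C7 is planar.
- MeLi/CeCl3 (THF, −78 °C) then adds 1,2 from the α face, controlled only by the C10 methyl, to give the 8β-hydroxy-8α-methyl allylic alcohol F3.
- Ozonolysis (O3, CH2Cl2, −78 °C; Me2S) proceeds through the ozonide F4 and releases the C7 ketone as the ketol acetal F5.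
- TMSOTf/iPr2NEt (CH2Cl2, −78 → 0 °C) eliminates methanol and silylates the alcohol and the ketone to the bis-silylated dienol ether F6, which K2CO3/MeOH at 0 °C desilylates to 24, where the route resumes.

Step 14. The process at risk is Lewis-acid ionisation of the C13–O bond of ring C once the enol ether is present (vinylogous acetal cleavage that ends in aromatisation of ring D to a furan), or incomplete elimination. The fallback sets out from 21 and avoids the silyl triflate. Exchange of the methoxy group for phenylselanyl (PhSeH, BF3·OEt2, CH2Cl2, −40 °C, before any enol ether exists) gives the 15-phenylselanyl ether F7. Oxidation with NaIO4/NaHCO3 in MeOH/H2O gives the selenoxide F8, whose syn elimination at rt removes a C14 hydrogen and forms the C14=C15 enol ether under neutral to basic conditions, returning to the route at 23.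

Further compounds
F1 | step 8 | (13S)-9α,13-epoxylabd-8(17)-en-15,16-olide (C13 epimer of 14) | C=C1CC[C@H]2C(C)(C)CCC[C@]2(C)[C@@]12CC[C@@]1(CC(=O)OC1)O2
F2 | step 13 | (13R,7E)-7-benzylidene-15-methoxy-9α,13:15,16-diepoxy-17-norlabdan-8-one | O=C1/C(=C/c3ccccc3)C[C@H]2C(C)(C)CCC[C@]2(C)[C@@]12CC[C@]1(CC(OC)OC1)O2
F3 | step 13 | (13R,7E)-7-benzylidene-15-methoxy-9α,13:15,16-diepoxylabdan-8β-ol (C17 methyl α) | C[C@]1(O)/C(=C/c3ccccc3)C[C@H]2C(C)(C)CCC[C@]2(C)[C@@]12CC[C@]1(CC(OC)OC1)O2
F4 | step 13 | ozonide of F3 (1,2,4-trioxolane across C7 and the benzylic carbon, both open) | C[C@]1(O)C3(OC(c4ccccc4)OO3)C[C@H]2C(C)(C)CCC[C@]2(C)[C@@]12CC[C@]1(CC(OC)OC1)O2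
F5 | step 13 | (13R)-8β-hydroxy-15-methoxy-9α,13:15,16-diepoxylabdan-7-one | C[C@]1(O)C(=O)C[C@H]2C(C)(C)CCC[C@]2(C)[C@@]12CC[C@]1(CC(OC)OC1)O2
F6 | step 13 | (13R)-7,8β-bis(trimethylsilyloxy)-9α,13:15,16-diepoxylabda-6,14-diene | C[C@]1(O[Si](C)(C)C)C(O[Si](C)(C)C)=C[C@H]2C(C)(C)CCC[C@]2(C)[C@@]12CC[C@]1(C=COC1)O2
F7 | step 14 | (13R)-15-phenylselanyl-9α,13:15,16-diepoxylabdane-7α,8β-diol (C15 open) | C[C@]1(O)[C@H](O)C[C@H]2C(C)(C)CCC[C@]2(C)[C@@]12CC[C@]1(CC([Se]c3ccccc3)OC1)O2
F8 | step 14 | selenoxide of F7 | C[C@]1(O)[C@H](O)C[C@H]2C(C)(C)CCC[C@]2(C)[C@@]12CC[C@]1(CC([Se](=O)c3ccccc3)OC1)O2
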